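All runs are simulated with constants of no real substance, noise included.

The unit I chose for a colleague's quick question was the fraction of the starting material charged: each turnover takes one reagent, so a fraction of product spends that fraction of the charge in reagent, from both phases together.

| flask | starting material | reagent in the second phase | remark | time | volume of the second phase over the first |
|---|---|---|---|---|---|
| noon | 2 mM | 3.3 mM | run made earlier |  |  |
| flask | 2.0 mM | 2.20 mM |  | 6.0 min | 0.50 |

- noon (time / s: product / %, starting material / %): 10.0: 11.4, 89.0; 12.0: 12.0, 89.5; 20.0: 17.3, 82.2; 30.0: 22.3, 77.7; 40.0: 26.2, 74.4; 60.0: 30.1, 70.4; 80.0: 32.8, 68.3

(readings scatter by 1 percentage point)

- amount of product at 6.0 min, in percent of the starting material charged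
- the change that raises the amount of product at 6.0 min, in percent of the starting material charged most ("none" if none brings more than 2 percentage points) (east / north / none)
- amount of product at 6.0 min, in percent of the starting material charged, after north

- east: doubling the transfer coefficient of the reagent in the second phase, all else as stated
- north: doubling the amount of reagent in the second phase, all else as stated

- in the second phase: reagent in the second phase; everything else is in the first
- charges count per volume of the first phase; a concentration in a rate is the amount of a species over the volume of its own phase; every rate counts per litre of the first phase
- reactions considered so far: starting material + reagent in the reaction phase <-> product; reagent in the reaction phase <-> reagent in the second phase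
- the earlier runs hold the two phases in the same ratio of volumes as the flask asked about

The noon gains shrank from 3.9 percentage points to 2.7 points over equal steps, so I read a time constant of 54.4 s and a level of 38.9%, both loose under a scatter of 1 point. At the level, with the phase ratio unchanged, I took the reagent in the reaction phase as a fixed share of the unspent reagent. The turnover quotient, the fraction turned over divided by the fraction left and by the unspent reagent, came to 0.252 mM⁻¹ at the level read from the noon run, and it is as loose as that level.

Six minutes is 6.62 such time constants, so I read the flask as levelled, under thermodynamic control. The quotient then gave me 29.0%, and 46.6% after north. Their hunch, the forecast, stood lower: 26%, and 42% after north, reading the noon levelling as “an equilibrium plateau, not a stalled reaction”.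

The flask gave 27.6%, and 44.8% after north, while east brought 0 points. starting material + reagent in the reaction phase ⇌ product (K = 320 M⁻¹, k = 580 M⁻¹ s⁻¹); reagent in the reaction phase ⇌ reagent in the second phase, rate k2*([reagent in the reaction phase] - [reagent in the second phase]/K2) per volume of the first phase (partition coefficient = 0.760, kL = 0.00740 s⁻¹)

I carried the quotient to the neighbouring flask, the same flask with 8.0 mM of starting material. Taking that flask as levelled too, the quotient gave me 17.2%. That neighbouring flask held 16.7% product at 6.00 min, with 83% of its starting material left.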